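Readings and results come from a simulation for substances that don't exist; noise was put on by code.

**Late plateau.** Late in the dusk run the product reading moves from 23.9% at 12.0 h to 26.7% at 15.0 h, so the curve of product against age is flattening. At 10.0 h the dusk, spring and summer runs read 23.9%, 21.8% and 19.6% for charges of 20 mM, 10 mM and 15 mM, all at c(protic impurity) = 20.0 mM. These readings of 23.9%, 21.8% and 19.6% do not rise in order of charge, but single readings with a scatter of 1 percentage point can hide a steady rise with charge, so they do not show that the yield is independent of charge. Freezing the yield at a given age and using one curve is therefore my approximation, and I carry that risk into eta, which receives its charge over 12.0 h and not at once.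

| flask | starting material | protic impurity | remark | time |
|---|---|---|---|---|
| dusk | 20 mM | 20 mM | run made earlier |  |
| spring | 10 mM | 20 mM | run made earlier |  |
| summer | 15 mM | 20 mM | run made earlier |  |
| eta | 20 mM (fed, over 12.0 h) | 20.0 mM | all but starting material at the start; starting material goes in evenly over 12.0 h, the run ends at 15 h | 15 h |
| gamma | 20 mM | 20.0 mM | a closed flask charged with all of it at once and left for 15 h | 15 h |
| beta | 20 mM | 20.0 mM | one stirred flow tank at steady state, fed with the mixture as stated, mean residence time 15 h |  |

| run | time / h | product / % |
|---|---|---|
| dusk | 2.50 | 0.1 |
| dusk | 5.00 | 10.9 |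
| dusk | 8.00 | 20.3 |
| dusk | 10.0 | 23.9 |
| dusk | 12.0 | 23.9 |
| dusk | 15.0 | 26.7 |
| spring | 0.667 | 0.3 |
| spring | 1.33 | 0 |
| spring | 2.00 | 0.3 |
| spring | 3.00 | 6.1 |
| spring | 5.00 | 10.2 |
| spring | 10.0 | 21.8 |
| summer | 1.50 | 0.8 |
| summer | 3.00 | 3.6 |
| summer | 5.00 | 10.2 |
| summer | 6.00 | 13.8 |
| summer | 8.00 | 17.4 |
| summer | 10.0 | 19.6 |

(standard deviation of a reading: 1 percentage point)

- the stated concentrations are those of everything mixed, before any reaction; amounts are the same in each set-up
- what was read earlier has a scatter of 1 percentage point, one standard deviation
- steps thought possible: starting material -> intermediate A; intermediate A -> intermediate B; intermediate B -> intermediate C; intermediate C <-> product; starting material + protic impurity -> quenched substrate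
- the feed brings no volume worth counting
- the earlier runs were made in a closed, stirred flask

- the set-up with the highest amount of product at the outlet or at the end, in percent of the starting material put in ("none" if the first two lie within 2 percentage points) (eta / gamma / beta / none)
- amount of product at the outlet or at the end, in percent of the starting material put in, eta
- amount of product at the outlet or at the end, in percent of the starting material put in, gamma
- amount of product at the outlet or at the end, in percent of the starting material put in, beta

**The ledger.** Of the starting material charged in the dusk run, 26.7% is booked as product at 15.0 h, while the other 73.3% lies unread among starting material, the intermediates and quenched substrate. Gamma repeats the dusk charge and time, so I enter 26.7% for it. Eta books its starting material in parcels: at the end the last parcel is 3.00 h old and the first 15 h, and the even feed weights each age equally. The curve at that youngest age interpolates to 2.26%. The age-mean yield, the dusk curve averaged evenly over the ages present at the end, comes by trapezia to 19.0%, and that is my entry for eta.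

**The forecast.** The forecast names gamma as best, with 17.5% for eta, 27% for gamma and 24.5% for beta. On eta it says “Averaging the batch curve over ages of 3–15 h gives about 17–18%”, and my trapezia stand 1.5 points above its figure.

**The result.** The flask gives 18.3% for eta, 27.8% for gamma and 21.3% for beta, so gamma is highest, and the age-mean yield lies 0.70 points above eta's figure.

    starting material → intermediate A (k = 7.00 × 10⁻⁵ s⁻¹)
    intermediate A → intermediate B (k = 3.90 × 10⁻⁴ s⁻¹)
    intermediate B → intermediate C (k = 8.60 × 10⁻⁵ s⁻¹)
    intermediate C ⇌ product (K = 2.60, k = 1.40 × 10⁻⁴ s⁻¹)
    starting material + protic impurity → quenched substrate (k = 0.00780 M⁻¹ s⁻¹)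

**Two clocks.** In gamma, at the concentrations as charged, the quench alone gives starting material a half-life of 1.2 h, shorter than the 2.8 h of its passing into intermediate A alone. With eta left to 150 h, its youngest parcel is 5.75 d old, and eta then gives 29.3%, as gamma gives 29.3%.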